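With hydroazulene numbering (C1 OAc, C3 C(OH)iPr, C4 aroyloxy, C6 C–Me, C8a C–Me), everything rests on the isolated trisubstituted C6=C7 olefin of the seven-membered ring C3a–C4–C5–C6–C7–C8–C8a. Ring-closing olefin metathesis joins a methallyl carbinol arm on C3a to an allyl arm on C8a, closing this last ring and placing the double bond in one operation, with the 1,3-diol left unprotected. The precursor is a fully substituted cyclopentane that already carries all five stereocentres; it is assembled from a 4-silyloxycyclopentenone by a cuprate addition–aldol three-component coupling followed by an organocerium addition.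

Key step: step 6

Remark: all intermediates are discussed with the hydroazulene numbering of the target (C1 to C8a). 3-Methylbut-3-enal is assumed not to be purchasable and is made fresh in step 3. Catalysts, buffers and coupling agents that add no atoms carry no number.

Step 1
Reactants: 1 (S)-4-[(tert-butyldimethylsilyl)oxy]cyclopent-2-en-1-one; 2 allylmagnesium bromide; 3 chlorotrimethylsilane
Product: 4 (3S,4S)-3-allyl-4-[(tert-butyldimethylsilyl)oxy]-1-[(trimethylsilyl)oxy]cyclopent-1-ene (allyl trans to the silyloxy group)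
Conditions: 2 (1.5 equiv), CuBr·SMe2 (1.5 equiv), 3 (3 equiv), THF, −78 °C; Et3N, pentane, cold aq. NaHCO3; used crude
Reagents that add atoms: allylmagnesium bromide, C=CC[Mg]Br; chlorotrimethylsilane, C[Si](C)(C)Cl
Why: TMSCl-accelerated conjugate addition of an allylcopper reagent (organocopper 1,4-addition) should deliver the allyl group to the β-carbon anti to the 4-silyloxy group and trap the enolate regiospecifically as its silyl enol ether, the new stereocentre being erased in step 2.

Step 2
Reactants: 4 (3S,4S)-3-allyl-4-[(tert-butyldimethylsilyl)oxy]-1-[(trimethylsilyl)oxy]cyclopent-1-ene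
Product: 5 (S)-3-allyl-4-[(tert-butyldimethylsilyl)oxy]cyclopent-2-en-1-one
Conditions: Pd(OAc)2 (1.05 equiv), MeCN, 23 °C
Reagents that add atoms: none
Why: Saegusa–Ito oxidation, in which the palladium(II) enolate formed from the silyl enol ether undergoes β-hydride elimination of its only β-hydrogen (on the allyl-bearing carbon), should restore the enone with the allyl group on the β-carbon and leave the silyloxy stereocentre untouched.

Step 3
Reactants: 6 3-methylbut-3-en-1-ol
Product: 7 3-methylbut-3-enal
Conditions: Dess–Martin periodinane, pyridine, CH2Cl2, 0 °C; filtered cold and used at once as a solution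
Reagents that add atoms: none
Why: Dess–Martin oxidation under pyridine-buffered, non-basic conditions should give the β,γ-unsaturated aldehyde without drift of the double bond into conjugation, and the cold solution is used at once because the aldehyde is volatile and isomerizes on storage.

Step 4
Reactants: 5 (S)-3-allyl-4-[(tert-butyldimethylsilyl)oxy]cyclopent-2-en-1-one; 7 3-methylbut-3-enal; 8 methyllithium
Product: 10 (2S,3R,4S)-3-allyl-4-[(tert-butyldimethylsilyl)oxy]-2-[(1S)-1-hydroxy-3-methylbut-3-en-1-yl]-3-methylcyclopentan-1-one, via lithium enolate 9 (not isolated)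
Conditions: 8 (2.6 equiv), CuI (1.3 equiv), Et2O, 0 °C; 5, −78 → −30 °C; then 7 (2.5 equiv), −78 °C; aq. NH4Cl
Reagents that add atoms: methyllithium (as lithium dimethylcuprate), C[Li]; 3-methylbut-3-enal, CC(=C)CC=O
Why: Tandem cuprate conjugate addition–aldol (three-component coupling), in which methyl should add to the β-carbon anti to the adjacent silyloxy group and so set the quaternary centre C8a with methyl trans and allyl cis to the C1 oxygen, after which the regiodefined enolate 9 should take up the aldehyde at C3a from the face of the small methyl group, away from the allyl and silyloxy groups, through a closed chair (Zimmerman–Traxler) transition state of the ring-locked (E)-enolate that gives the anti relation between C3a and the C4 carbinol.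

Step 5
Reactants: 10 (2S,3R,4S)-3-allyl-4-[(tert-butyldimethylsilyl)oxy]-2-[(1S)-1-hydroxy-3-methylbut-3-en-1-yl]-3-methylcyclopentan-1-one; 11 isopropylmagnesium chloride
Product: 12 (1R,2S,3R,4S)-3-allyl-4-[(tert-butyldimethylsilyl)oxy]-2-[(1S)-1-hydroxy-3-methylbut-3-en-1-yl]-3-methyl-1-(propan-2-yl)cyclopentan-1-ol
Conditions: anhydrous CeCl3 (4 equiv), 11 (4 equiv), THF, −78 °C; then 10, −78 → −40 °C; aq. NH4Cl
Reagents that add atoms: isopropylmagnesium chloride, CC(C)[Mg]Cl
Why: Organocerium 1,2-addition, in which the weakly basic isopropylcerium reagent should add to the enolizable β-hydroxy ketone without retro-aldol cleavage or β-elimination of the silyloxy group and approach the C3 carbonyl from the face of the C3a hydrogen, anti to the C3a side chain held on the other face by the C4 alkoxide chelate, so that the tertiary hydroxyl ends up cis to that side chain.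

Step 6
Reactants: 12 (1R,2S,3R,4S)-3-allyl-4-[(tert-butyldimethylsilyl)oxy]-2-[(1S)-1-hydroxy-3-methylbut-3-en-1-yl]-3-methyl-1-(propan-2-yl)cyclopentan-1-ol
Product: 13 (1S,3R,3aS,4S,8aR)-1-[(tert-butyldimethylsilyl)oxy]-6,8a-dimethyl-3-(propan-2-yl)-1,2,3,3a,4,5,8,8a-octahydroazulene-3,4-diol
Conditions: Grubbs second-generation catalyst (5 mol %), CH2Cl2 (0.005 M), 40 °C
Reagents that add atoms: none
Why: Ring-closing olefin metathesis by the Chauvin mechanism: the ruthenium alkylidene loads on the unhindered allyl terminus at C8a, undergoes [2+2] cycloaddition with the 1,1-disubstituted methallyl olefin of the C4 arm and cycloreverts with loss of ethylene, which drives the reaction. The closest known reaction type is the RCM of a monosubstituted/1,1-disubstituted diene to a trisubstituted cycloheptene fused to a cyclopentane, a closure well established for hydroazulene terpenoids. The seven-membered ring is closed at the C6=C7 bond between the two olefin termini, as an endocyclic Z olefin, the only geometry the ring allows. No stereocentre is created: the trans ring fusion is dictated by the trans arms already fixed at C3a and C8a, and C1, C3 and C4 are spectators. The step needs only chemoselectivity for cyclization over oligomerization and freedom from olefin migration, which high dilution, the absence of any third olefin and the tolerance of the catalyst for the free secondary and tertiary hydroxyls should secure.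

Step 7
Reactants: 13 (1S,3R,3aS,4S,8aR)-1-[(tert-butyldimethylsilyl)oxy]-6,8a-dimethyl-3-(propan-2-yl)-1,2,3,3a,4,5,8,8a-octahydroazulene-3,4-diol; 14 4-acetoxybenzoic acid
Product: 15 (1S,3R,3aS,4S,8aR)-1-[(tert-butyldimethylsilyl)oxy]-3-hydroxy-6,8a-dimethyl-3-(propan-2-yl)-1,2,3,3a,4,5,8,8a-octahydroazulen-4-yl 4-acetoxybenzoate
Conditions: 14, EDC·HCl, DMAP (cat.), CH2Cl2, 0 → 23 °C
Reagents that add atoms: 4-acetoxybenzoic acid, CC(=O)Oc1ccc(cc1)C(=O)O
Why: Steglich esterification should acylate only the secondary C4 hydroxyl, with retention, because the tertiary C3 hydroxyl flanked by isopropyl is inert to the acylpyridinium and C1 still carries its silyl ether.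

Step 8
Reactants: 15 (1S,3R,3aS,4S,8aR)-1-[(tert-butyldimethylsilyl)oxy]-3-hydroxy-6,8a-dimethyl-3-(propan-2-yl)-1,2,3,3a,4,5,8,8a-octahydroazulen-4-yl 4-acetoxybenzoate
Product: 16 (1S,3R,3aS,4S,8aR)-1,3-dihydroxy-6,8a-dimethyl-3-(propan-2-yl)-1,2,3,3a,4,5,8,8a-octahydroazulen-4-yl 4-acetoxybenzoate
Conditions: HF·pyridine, pyridine, THF, 0 → 23 °C
Reagents that add atoms: none
Why: Fluoride-mediated desilylation under acidic conditions should cleave the secondary silyl ether while the base-labile aryl acetate, the benzoate and the tertiary alcohol stay intact.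

Step 9
Reactants: 16 (1S,3R,3aS,4S,8aR)-1,3-dihydroxy-6,8a-dimethyl-3-(propan-2-yl)-1,2,3,3a,4,5,8,8a-octahydroazulen-4-yl 4-acetoxybenzoate; 17 acetic anhydride
Product: 19 (1S,3R,3aS,4S,8aR)-1-acetoxy-3-hydroxy-6,8a-dimethyl-3-(propan-2-yl)-1,2,3,3a,4,5,8,8a-octahydroazulen-4-yl 4-hydroxybenzoate (CNP0275279.1), via diacetate 18 (not isolated)
Conditions: 17, DMAP (cat.), pyridine, CH2Cl2, 23 °C; then pyrrolidine (excess), 0 °C
Reagents that add atoms: acetic anhydride, CC(=O)OC(C)=O
Why: DMAP-catalysed acetylation should esterify the secondary C1 hydroxyl (the hindered tertiary C3 hydroxyl does not react), and the following chemoselective aminolysis relies on the aryl acetate being an activated ester with a phenoxide leaving group, cleaved by pyrrolidine far faster than the secondary alkyl acetate or the benzoate.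

Compound list
1 | (S)-4-[(tert-butyldimethylsilyl)oxy]cyclopent-2-en-1-one | O=C1C=C[C@@H](O[Si](C)(C)C(C)(C)C)C1 | starting material
2 | allylmagnesium bromide | C=CC[Mg]Br | starting material
3 | chlorotrimethylsilane | C[Si](C)(C)Cl | starting material
4 | (3S,4S)-3-allyl-4-[(tert-butyldimethylsilyl)oxy]-1-[(trimethylsilyl)oxy]cyclopent-1-ene | C[Si](C)(C)OC1=C[C@H](CC=C)[C@@H](O[Si](C)(C)C(C)(C)C)C1 | intermediate
5 | (S)-3-allyl-4-[(tert-butyldimethylsilyl)oxy]cyclopent-2-en-1-one | O=C1C=C(CC=C)[C@@H](O[Si](C)(C)C(C)(C)C)C1 | intermediate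
6 | 3-methylbut-3-en-1-ol | CC(=C)CCO | starting material
7 | 3-methylbut-3-enal | CC(=C)CC=O | intermediate
8 | methyllithium | C[Li] | starting material
9 | lithium (3R,4S)-3-allyl-4-[(tert-butyldimethylsilyl)oxy]-3-methylcyclopent-1-en-1-olate | [Li]OC1=C[C@@](C)(CC=C)[C@@H](O[Si](C)(C)C(C)(C)C)C1 | intermediate
10 | (2S,3R,4S)-3-allyl-4-[(tert-butyldimethylsilyl)oxy]-2-[(1S)-1-hydroxy-3-methylbut-3-en-1-yl]-3-methylcyclopentan-1-one | O=C1C[C@H](O[Si](C)(C)C(C)(C)C)[C@](C)(CC=C)[C@H]1[C@@H](O)CC(C)=C | intermediate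
11 | isopropylmagnesium chloride | CC(C)[Mg]Cl | starting material
12 | (1R,2S,3R,4S)-3-allyl-4-[(tert-butyldimethylsilyl)oxy]-2-[(1S)-1-hydroxy-3-methylbut-3-en-1-yl]-3-methyl-1-(propan-2-yl)cyclopentan-1-ol | CC(C)[C@]1(O)C[C@H](O[Si](C)(C)C(C)(C)C)[C@](C)(CC=C)[C@H]1[C@@H](O)CC(C)=C | intermediate
13 | (1S,3R,3aS,4S,8aR)-1-[(tert-butyldimethylsilyl)oxy]-6,8a-dimethyl-3-(propan-2-yl)-1,2,3,3a,4,5,8,8a-octahydroazulene-3,4-diol | CC(C)(C)[Si](C)(C)O[C@H]1C[C@@](O)(C(C)C)[C@@H]2[C@@H](O)CC(C)=CC[C@@]12C | intermediate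
14 | 4-acetoxybenzoic acid | CC(=O)Oc1ccc(cc1)C(=O)O | starting material
15 | (1S,3R,3aS,4S,8aR)-1-[(tert-butyldimethylsilyl)oxy]-3-hydroxy-6,8a-dimethyl-3-(propan-2-yl)-1,2,3,3a,4,5,8,8a-octahydroazulen-4-yl 4-acetoxybenzoate | CC(C)(C)[Si](C)(C)O[C@H]1C[C@@](O)(C(C)C)[C@@H]2[C@@H](OC(=O)c3ccc(OC(C)=O)cc3)CC(C)=CC[C@@]12C | intermediate
16 | (1S,3R,3aS,4S,8aR)-1,3-dihydroxy-6,8a-dimethyl-3-(propan-2-yl)-1,2,3,3a,4,5,8,8a-octahydroazulen-4-yl 4-acetoxybenzoate | O[C@H]1C[C@@](O)(C(C)C)[C@@H]2[C@@H](OC(=O)c3ccc(OC(C)=O)cc3)CC(C)=CC[C@@]12C | intermediate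
17 | acetic anhydride | CC(=O)OC(C)=O | starting material
18 | (1S,3R,3aS,4S,8aR)-1-acetoxy-3-hydroxy-6,8a-dimethyl-3-(propan-2-yl)-1,2,3,3a,4,5,8,8a-octahydroazulen-4-yl 4-acetoxybenzoate | CC(=O)O[C@H]1C[C@@](O)(C(C)C)[C@@H]2[C@@H](OC(=O)c3ccc(OC(C)=O)cc3)CC(C)=CC[C@@]12C | intermediate
19 | (1S,3R,3aS,4S,8aR)-1-acetoxy-3-hydroxy-6,8a-dimethyl-3-(propan-2-yl)-1,2,3,3a,4,5,8,8a-octahydroazulen-4-yl 4-hydroxybenzoate (CNP0275279.1) | CC(=O)O[C@H]1C[C@@](O)(C(C)C)[C@@H]2[C@@H](OC(=O)c3ccc(O)cc3)CC(C)=CC[C@@]12C | target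

Total step count: 9. Longest linear sequence: 8 steps (1, 2, 4, 5, 6, 7, 8, 9 from compound 1); step 3 is a one-step branch.

Steps most likely to fail

Step 4. What may go wrong: erosion of the anti/syn selectivity at C4 through aldolate equilibration or open transition states, so that the carbinol centre forms as a mixture. The fallback sets out from 10 and comes back at 13, and makes the aldol configuration at C4 irrelevant. The adduct is carried on together with its C4 epimer, the syn-aldol F1, through steps 5 and 6. This should give, beside 12 and 13, the epimeric diene diol F2 and the epimeric bicyclic diol F3. The mixture of 13 and F3 is oxidized at the secondary carbinol only (Dess–Martin periodinane, pyridine, CH2Cl2, 0 °C) to the single β-hydroxy ketone F4. Hydroxyl-directed Evans–Saksena reduction (Me4NBH(OAc)3, MeCN/AcOH, −30 °C) should then deliver hydride intramolecularly from the C3 alkoxyborohydride to the β-face of the C4 carbonyl and return the anti-1,3-diol 13 alone.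

Step 5. What may go wrong: retro-aldol cleavage of the metal aldolate, or reduction and enolization of the hindered ketone by the isopropyl reagent in place of addition. The fallback sets out from 10 and comes back at 12, and masks the aldol hydroxyl first. Silylation (Et3SiCl, imidazole, DMF, 0 °C) should give the triethylsilyl ether F5, which can no longer fragment. Addition of the cerium reagent made from 11 (THF, −78 °C) should give the tertiary carbinol F6. The secondary triethylsilyl ether is then removed in the presence of the tert-butyldimethylsilyl ether (PPTS, MeOH, 0 °C) to return 12.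

Step 1. What may go wrong: competing 1,2-addition of the allyl metal to the carbonyl group in place of conjugate addition. The fallback sets out from 1 and comes back at 4, and uses the 1,2-addition on purpose. Addition of 2 to the carbonyl group of 1 (THF, −78 °C) should give the tertiary alcohol F7 as a mixture of carbinol epimers. Anionic oxy-Cope rearrangement (KH, 18-crown-6, THF, 0 → 23 °C) transfers the allyl group to the β-carbon and forms the same regiodefined enolate. Silylation with 3 (Et3N, −78 °C) should give 4 together with its cis isomer F8, and both converge on 5 in step 2.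

Further compounds
F1 | step 4 | (2S,3R,4S)-3-allyl-4-[(tert-butyldimethylsilyl)oxy]-2-[(1R)-1-hydroxy-3-methylbut-3-en-1-yl]-3-methylcyclopentan-1-one (C4 epimer of 10) | O=C1C[C@H](O[Si](C)(C)C(C)(C)C)[C@](C)(CC=C)[C@H]1[C@H](O)CC(C)=C
F2 | step 4 | (1R,2S,3R,4S)-3-allyl-4-[(tert-butyldimethylsilyl)oxy]-2-[(1R)-1-hydroxy-3-methylbut-3-en-1-yl]-3-methyl-1-(propan-2-yl)cyclopentan-1-ol (C4 epimer of 12) | CC(C)[C@]1(O)C[C@H](O[Si](C)(C)C(C)(C)C)[C@](C)(CC=C)[C@H]1[C@H](O)CC(C)=C
F3 | step 4 | (1S,3R,3aS,4R,8aR)-1-[(tert-butyldimethylsilyl)oxy]-6,8a-dimethyl-3-(propan-2-yl)-1,2,3,3a,4,5,8,8a-octahydroazulene-3,4-diol (C4 epimer of 13) | CC(C)(C)[Si](C)(C)O[C@H]1C[C@@](O)(C(C)C)[C@@H]2[C@H](O)CC(C)=CC[C@@]12C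
F4 | step 4 | (1S,3R,3aR,8aR)-1-[(tert-butyldimethylsilyl)oxy]-3-hydroxy-6,8a-dimethyl-3-(propan-2-yl)-2,3,3a,5,8,8a-hexahydroazulen-4(1H)-one | CC(C)(C)[Si](C)(C)O[C@H]1C[C@@](O)(C(C)C)[C@@H]2C(=O)CC(C)=CC[C@@]12C
F5 | step 5 | (2S,3R,4S)-3-allyl-4-[(tert-butyldimethylsilyl)oxy]-3-methyl-2-[(1S)-3-methyl-1-[(triethylsilyl)oxy]but-3-en-1-yl]cyclopentan-1-one | O=C1C[C@H](O[Si](C)(C)C(C)(C)C)[C@](C)(CC=C)[C@H]1[C@@H](O[Si](CC)(CC)CC)CC(C)=C
F6 | step 5 | (1R,2S,3R,4S)-3-allyl-4-[(tert-butyldimethylsilyl)oxy]-3-methyl-2-[(1S)-3-methyl-1-[(triethylsilyl)oxy]but-3-en-1-yl]-1-(propan-2-yl)cyclopentan-1-ol | CC(C)[C@]1(O)C[C@H](O[Si](C)(C)C(C)(C)C)[C@](C)(CC=C)[C@H]1[C@@H](O[Si](CC)(CC)CC)CC(C)=C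
F7 | step 1 | (4S)-1-allyl-4-[(tert-butyldimethylsilyl)oxy]cyclopent-2-en-1-ol (both C1 epimers) | C=CCC1(O)C=C[C@@H](O[Si](C)(C)C(C)(C)C)C1
F8 | step 1 | (3R,4S)-3-allyl-4-[(tert-butyldimethylsilyl)oxy]-1-[(trimethylsilyl)oxy]cyclopent-1-ene (cis isomer of 4) | C[Si](C)(C)OC1=C[C@@H](CC=C)[C@@H](O[Si](C)(C)C(C)(C)C)C1
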